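The numbers in the tables stem from a simulated flask with constants of no real substance; the scatter is artificial.

How far will E have gone in the south flask at 3.0 h, and how long will its chains be?

| flask | E | X | remark | time |
|---|---|---|---|---|
| south | 1.4 M | 66 mM | the very flask that is asked about, followed so far |  |
| west | 2.1 M | 66 mM | run made earlier |  |
| flask | 1.4 M | 66 mM |  | 3.0 h |

- south (time / min: L / %, E / %): 20.0: 0.6, 98.9; 40.0: 4.9, 94.2; 50.0: 7.9, 91.4; 80.0: 16.4, 82.3
- west (time / min: L / %, E / %): 15.0: 1.2, 99.4; 40.0: 7.3, 92.5; 80.0: 20.4, 78.4; 120: 31.3, 67.2

(scatter of a reading: 0.3 percentage points)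

* average number of monomer units in a chain (chains begun, living or dead) at 3.0 h
* part of the E that has reacted at 3.0 h

- the average divides the monomer in chains by the number of chains begun, living and dead together
- what may be going on: E + J -> D + L; E + D -> L + D; L + D -> E + D; D + E -> Q; X <-> J
- the earlier runs do not show the number of chains; that part of a forecast is a guess

Take the south run in slow motion. At the start, L stands at 0.6% after 20.0 min and 7.9% after 50.0 min, which reads as chains still being begun, so expect a delay when you repeat it.

In the middle, set the two runs side by side over similar times, since both had the same charge of X. The south run loses E at 0.00425 M min⁻¹ around 1.22 M. The west run loses it at 0.00740 M min⁻¹ around 1.79 M. The rate ratio, 1.74, is larger than the concentration ratio, 1.47, so the rate is not simply proportional to c_E. Chains also give E back, and a line through the two points reaches zero rate at the ceiling concentration, the c_E at which growth and return balance (the equilibrium monomer concentration):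

slope = (0.00740 M min⁻¹ − 0.00425 M min⁻¹) / (1.79 M − 1.22 M) = 0.00545 min⁻¹

ceiling = 1.22 M − 0.00425 M min⁻¹ / slope = 0.437 M

This is a reading: it carries the scatter of the runs, and it takes the number of living ends to be the same in both runs, which the readings do not show.

Towards the end, the excess of c_E over the ceiling should shrink exponentially, provided the number of living ends holds. Starting from 80.0 min, I reckon c_E at 3.0 h as 0.852 M, which means 39.2% reacted.

The forecast says 37.5% (33.5% to 41.5%) and a dp of 8.3 (7 to 13). It also “suggests reversible propagation with a ceiling” near 0.5 M, so its ceiling and conversion differ from mine. Of its dp it says “This part is a guess”.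

The flask gives:

36.6% reacted and a dp of 7.93.

    E + J → D + L (k = 3.86 × 10⁻⁴ M⁻¹ s⁻¹)
    E + D → L + D, rate k2*[D]*[E] (k = 0.00515 M⁻¹ s⁻¹)
    L + D → E + D, rate k3*[D] as long as [L] is above zero (k = 0.00352 s⁻¹)
    D + E → Q (k = 1.90 × 10⁻⁴ M⁻¹ s⁻¹)
    X ⇌ J (K = 8.30, k = 3.78 × 10⁻⁴ s⁻¹)

At 3.00 h the south flask holds 0.887 M of E, against the 0.852 M reckoned. The neighbour flask charged with 0.35 M of E starts below the ceiling read from the runs, 0.437 M, and by the reckoning its E has no excess to turn into chains. At 3.00 h that neighbour holds 96.7% of its E and L at 0.0439%, with a dp of 0.00382. Nearly all of the 3.26% that reacted there stands as Q, at 3.22%.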